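The runs are simulated for an exercise.

You read theta at 5.0 min, so first ask whether the clock still matters.

in all of them: substrate 0.20 M
- dusk: reagent 0.80 M; capture agent 0.30 M; run made earlier
- beta: reagent 0.800 M; capture agent 0.200 M; time 5.0 min
- theta: reagent 0.100 M; capture agent 0.200 M; time 5.0 min

dusk run (percent of the substrate charged)

| time / s | first product / % | tris adduct / % |
|---|---|---|
| 10.0 | 20.0 | 16.1 |
| 15.0 | 14.3 | 27.4 |
| 25.0 | 7.0 | 46.2 |
| 40.0 | 2.9 | 60.9 |
| 60.0 | 1.4 | 70.1 |
| 120 | 0.5 | 70.6 |

(each reading ± 0.5 percentage points)

- no earlier run changes the charge of capture agent; that part of a forecast is a guess In dusk, first product falls at 0.0700 s⁻¹ between its first and third readings. Dividing by the charged reagent gives k = 0.0875 L mol⁻¹ s⁻¹, a rough figure read from scattered readings. Against theta's substrate, reagent's half-life is then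

h = ln(2)/(k × substrate) = 0.660 min,

shorter than the time of reading. So I expect theta's reagent, the limiting reagent, to be used up by the reading, and a count to tell how far the additions went. The addition count a is reagent charged over substrate charged, the additions available per substrate:

a = 0.500

Way one lets every step run equally fast, which gives first product a·exp(−a) = 30.3 %. But equal steps at dusk's rate put 34.8 % at dusk's first reading, and 20.0 % was read, so this way cheats.

Way two lets first product take reagent s times as fast as substrate. With x the substrate left, M the first product and later adducts ignored:

M = (x − x^s)/(s − 1), a ≈ M + 2(1 − x − M)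

Dusk's first product is already falling after that reading, so its peak lies earlier and should stand at or above the reading. Taking s = 3 gives a peak of 19.2 %, below the reading, while s = 2 gives 25.0 %, above it, so I take s = 2 as a rough reading. Trying x = 0.634 gives M = 23.2 % and a count of 0.500, which meets a. I commit to that for theta, with capture agent's effect a guess.

- which of these holds the largest part of the substrate at the end of beta (bis adduct / tetra adduct / tris adduct / substrate / first product)
- which of these holds the largest part of the substrate at the end of theta (bis adduct / tetra adduct / tris adduct / substrate / first product)
- first product at the end of theta, in percent of the substrate charged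

The forecast gives tris adduct for beta, substrate for theta and 15 % of first product, by “Sharing reagent among adducts”; my figure is higher.

The flasks give tris adduct, substrate and 14.3 %.

    substrate + reagent → first product (k = 0.210 L mol⁻¹ s⁻¹)
    reagent + first product → bis adduct (k = 0.400 L mol⁻¹ s⁻¹)
    reagent + bis adduct → tris adduct (k = 0.140 L mol⁻¹ s⁻¹)
    reagent + tris adduct → tetra adduct (k = 0.0140 L mol⁻¹ s⁻¹)
    2 substrate → self-condensation product (k = 0.00560 L mol⁻¹ s⁻¹)
    first product + capture agent → trapped intermediate (k = 0.00900 L mol⁻¹ s⁻¹)

Theta's reagent stood at 0.152 % at 2.50 min, with first product at 18.3 %; by 5.00 min first product had fallen to 14.3 % as trapped intermediate rose from 4.95 % to 9.02 %. Counting that one addition too, theta's adducts hold 50.0 % against a of 50.0 %. The neighbour of theta with 0.40 M of reagent has a = 2.00, and its reagent stands at 0.0376 %. It ends with bis adduct at 37.2 %, first product at 6.92 %, and a count of 200 %.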